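**Plan**

Retrosynthesis: δ-lactone ring B is opened at its acyl C–O bond to a 1,5-diol; the orthoester cage is unlocked at the two C–O bonds of the orthoester carbon and at the acyl C–O bond of the cage γ-lactone; the resulting side chain is cut at Cc–Cd (aldol), Ca–Cb (Michael) and Ca–CH3; the spiro γ-lactone is cut at C1–CH2 and at its acyl C–O bond to a ring-A ketone and methyl acrylate; ring A goes back to (R)-carvone.
Feature: ring C, the spiro tetrahydrofuran, meets ring A at the tertiary C1–O carbon beside quaternary C6; C1 and its ring oxygen are a ketone, and the other three ring-C carbons (CH2, Ca, orthoester carbon) are the β-, α- and carbonyl carbons of an acrylate, so ring C can be made as a γ-lactone whose carbonyl later becomes the orthoester carbon.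
Forward: ring A is dressed first (C6 by double alkylation, 1,3-transposition of the enone, hydroboration to the C1 carbinol and oxidation), ring C is closed as the γ-lactone in the key step, the side chain is joined by methylation, Michael and aldol additions, acid closes the three cage rings at once, and ring B is closed last by oxidative lactonisation.
Stereochemistry: C5 from carvone; C6 by alkylation anti to the C5 group; C3 by Luche reduction; C2 by hydroboration anti to the C3 silyloxy and axial C6 groups; C1 by axial ketyl attack; Ca by the lactone face; Cb by a closed Michael transition state; Cc and Cd by allylic strain and a chair aldol transition state; orthoester and ketal carbons by the cage geometry.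
Numbering and remarks: ring A keeps the carvone numbering (C1 carbonyl/spiro carbon, C2 methyl, C3 oxygen, C5 side chain, C6 quaternary); Ca = lactone α-carbon, Cb = CH–CH3, Cc = ester α-carbon, Cd = carbinol. (R)-Carvone is used because its carbonyl, methyl and side chain then map onto C1, C2 and C5 directly. Ring B is carried as a benzyl ether and a silyl ether so that the spiro γ-lactone is the only enolisable ester while the side chain is built.

Key step: step 13

Step 1
Reactants: 1 (R)-(−)-carvone
Product: 2 (5R)-5-(2-hydroxypropan-2-yl)-2-methylcyclohex-2-en-1-one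
Conditions: 50% aq. H2SO4, 0 °C
Reagents that add atoms: water (O)
Why: Acid-catalysed hydration of the isopropenyl group proceeds through the tertiary cation while the protonated enone is deactivated, so only the side chain reacts and the C5 stereocentre of carvone is carried over unchanged.

Step 2
Reactants: 2 (5R)-5-(2-hydroxypropan-2-yl)-2-methylcyclohex-2-en-1-one
Product: 3 (5R)-2-methyl-5-[2-(triethylsilyloxy)propan-2-yl]cyclohex-2-en-1-one
Conditions: TESOTf, 2,6-lutidine, CH2Cl2, −78 °C
Reagents that add atoms: triethylsilyl trifluoromethanesulfonate (CC[Si](CC)(CC)OS(=O)(=O)C(F)(F)F)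
Why: Silyl ether formation with a silyl triflate and a hindered pyridine base is the standard way to cap a tertiary alcohol, and the cap keeps the hydroxyl from quenching the amide bases and from adding to the C1 carbonyl later.

Step 3
Reactants: 3 (5R)-2-methyl-5-[2-(triethylsilyloxy)propan-2-yl]cyclohex-2-en-1-one; 4 benzyl chloromethyl ether
Product: 5 (5R,6R)-6-(benzyloxymethyl)-2-methyl-5-[2-(triethylsilyloxy)propan-2-yl]cyclohex-2-en-1-one (CH2OBn trans to the C5 group)
Conditions: LiN(i-Pr)2, THF, −78 °C; then 4, −78 → −40 °C
Reagents that add atoms: benzyl chloromethyl ether 4 (ClCOCc1ccccc1)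
Why: Kinetic α′-deprotonation of the enone at C6 gives the cross-conjugated lithium dienolate, which is C-alkylated by the reactive α-chloro ether (enolate alkylation) trans to the neighbouring C5 group; this centre is planarised again in step 4.

Step 4
Reactants: 5 (5R,6R)-6-(benzyloxymethyl) enone; 6 allyl bromide
Product: 7 (5R,6S)-6-allyl-6-(benzyloxymethyl)-2-methyl-5-[2-(triethylsilyloxy)propan-2-yl]cyclohex-2-en-1-one (CH2OBn cis and allyl trans to the C5 group)
Conditions: LiN(i-Pr)2, THF, −78 °C; then DMPU, 6, −78 → 0 °C
Reagents that add atoms: allyl bromide 6 (C=CCBr)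
Why: Enolate alkylation of the re-formed C6 enolate by allyl bromide takes place on the face opposite the adjacent C5 silyloxypropyl group, so the allyl group ends trans and the benzyloxymethyl group cis to it, which sets quaternary C6; an allyl group serves as the three-carbon arm because an acrylate would add twice to the dienolate and give a bicyclo[2.2.2]octanone.

Step 5
Reactants: 7 (5R,6S)-6-allyl-6-(benzyloxymethyl) enone
Product: 8 2,3-epoxy ketone of 7 (epoxide oxygen trans to the C5 group)
Conditions: 30% aq. H2O2, NaOH (cat.), MeOH, 0 °C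
Reagents that add atoms: hydrogen peroxide (OO)
Why: Nucleophilic (Weitz–Scheffer) epoxidation attacks only the electron-poor enone alkene, axial addition of hydroperoxide anti to the C5 group giving the trans epoxide, whose configuration is of no consequence because C2 and C3 are planarised in steps 6 and 7.

Step 6
Reactants: 8 2,3-epoxy ketone
Product: 9 transposed allylic alcohol (C3–OH trans to the C5 group; C1=C2 alkene)
Conditions: N2H4·H2O, AcOH (cat.), MeOH, 0 °C → rt, argon
Reagents that add atoms: none
Why: Wharton transposition: the hydrazone of the epoxy ketone opens the epoxide to an alkenyl diazene that loses N2, which moves the oxygen from C1 to C3 and the alkene to C1=C2; the C3 carbinol inherits the epoxide configuration, which is erased in step 7.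

Step 7
Reactants: 9 transposed allylic alcohol
Product: 10 transposed enone (C3 ketone; C1=C2 alkene; C6 quaternary)
Conditions: Dess–Martin periodinane, pyridine, CH2Cl2, 0 °C → rt
Reagents that add atoms: none
Why: Dess–Martin oxidation of the secondary allylic alcohol gives the enone with the carbonyl now at C3 and clears the C3 stereocentre; C5 and C6 are not enolisable in this enone.

Step 8
Reactants: 10 transposed enone
Product: 11 cis allylic alcohol (C3–OH cis to the C5 group)
Conditions: NaBH4, CeCl3·7H2O, MeOH, −40 °C
Reagents that add atoms: none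
Why: Luche 1,2-reduction: as in the reduction of carvone to cis-carveol, hydride adds to C3 along the axial direction of the half-chair that keeps the C5 group equatorial, so the new hydroxyl is equatorial and cis to the C5 group.

Step 9
Reactants: 11 cis allylic alcohol
Product: 12 C3 tert-butyldimethylsilyl ether of 11
Conditions: TBSCl, imidazole, DMF, rt
Reagents that add atoms: tert-butyldimethylsilyl chloride (CC(C)(C)[Si](C)(C)Cl)
Why: Imidazole-promoted silyl ether formation on the unhindered secondary allylic alcohol protects C3–OH and turns it into a bulky allylic substituent for the next step.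

Step 10
Reactants: 12 C3 silyl ether
Product: 14 diol with C1–OH and a 3-hydroxypropyl arm on C6 (C2 methyl cis to C3–OTBS; C1–OH trans to both), via bis(alkylborane) 13 (not isolated)
Conditions: BH3·THF, THF, 0 °C → rt; then NaOH, 30% aq. H2O2, 0 °C → rt
Reagents that add atoms: hydrogen peroxide (OO)
Why: Hydroboration places boron on the less substituted carbon of both alkenes (C1 of the ring alkene and the terminal allyl carbon) and adds H and B syn from the ring face opposite the allylic C3 silyloxy group and the pseudo-axial C6 benzyloxymethyl group, so C2–H is delivered trans to them and the C2 methyl ends cis to C3–O, and oxidation of the C–B bonds with retention gives the diol.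

Step 11
Reactants: 14 diol
Product: 15 primary tert-butyldimethylsilyl ether of 14 (C1–OH free)
Conditions: TBSCl, imidazole, CH2Cl2, 0 °C
Reagents that add atoms: tert-butyldimethylsilyl chloride (CC(C)(C)[Si](C)(C)Cl)
Why: Silyl ether formation is selective for the primary alcohol because the C1 hydroxyl is secondary, axial and flanked by quaternary C6 and the methyl-bearing C2.

Step 12
Reactants: 15 mono-protected diol
Product: 16 ring-A ketone (C1 ketone; axial C2 methyl cis to C3–OTBS)
Conditions: Dess–Martin periodinane, pyridine, CH2Cl2, rt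
Reagents that add atoms: none
Why: Dess–Martin oxidation under buffered, base-free conditions converts the hindered C1 carbinol into the ketone while the C2 methyl, which is axial and the less stable epimer, is kept because its C2–H bond is equatorial and poorly aligned with the carbonyl π system for enolisation.

Step 13
Reactants: 16 ring-A ketone; 17 methyl acrylate
Product: 19 spiro γ-lactone (ring C as lactone; lactone oxygen on C1 cis to the C2/C3/C5 substituents), via samarium alkoxide ester 18 (not isolated)
Conditions: SmI2 (2.5 equiv), 17, t-BuOH, THF, −78 → 0 °C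
Reagents that add atoms: methyl acrylate 17 (C=CC(=O)OC)
Why: SmI2 transfers one electron to the C1 ketone, the ketyl radical anion adds to the β-carbon of methyl acrylate to form the C1–CH2 bond, and a second electron reduces the α-ester radical to a samarium enolate that t-BuOH protonates to give alkoxide ester 18. The trivalent samarium alkoxide then attacks the methyl ester in a 5-exo-trig acyl substitution, expels methoxide and closes ring C as the spiro γ-lactone. The closest known reaction type is the SmI2-mediated reductive coupling of ketones with acrylates to γ-butyrolactones. The one new stereocentre, C1, is set by the chair of ring A: the C2 methyl and the C6 benzyloxymethyl group are both axial on one face, so the acrylate is taken up axially on the other face and the ring oxygen ends equatorial, cis to the C2, C3 and C5 substituents. The step needs chemoselectivity for the ketone and tolerance of a carbonyl beside a quaternary carbon; 16 secures both because its other functions are only silyl and benzyl ethers, and because ketyl formation is an electron transfer that steric shielding does not stop while the crowded ketyl cannot dimerise to a pinacol.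

Step 14
Reactants: 19 spiro γ-lactone; 20 iodomethane
Product: 21 α-methyl spiro γ-lactone (either epimer at Ca)
Conditions: LiN(i-Pr)2, THF, −78 °C; then 20, −78 → −40 °C
Reagents that add atoms: iodomethane 20 (CI)
Why: The spiro γ-lactone carries the only acidic C–H bonds in 19, so its lithium enolate forms cleanly and is methylated (enolate alkylation); the configuration of the new α-centre is irrelevant because it becomes trigonal again in step 15.

Step 15
Reactants: 21 α-methyl spiro γ-lactone; 22 methyl (E)-crotonate
Product: 23 Michael adduct (quaternary Ca; Cb methine; methyl ester)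
Conditions: LiN(i-Pr)2, THF, −78 °C; then 22, −78 °C; AcOH, −78 °C
Reagents that add atoms: methyl (E)-crotonate 22 (C/C=C/C(=O)OC)
Why: Michael addition of the tetrasubstituted lithium lactone enolate to the enoate forms the Ca–Cb bond on the lactone face next to the C2–H of ring A (the other face is covered by the equatorial chain on C6), and the chelated, synclinal closed transition state of the ring-fixed E(O)-enolate with the (E)-enoate puts the crotonate methyl syn to the lactone CH2, which is the relative configuration of Ca and Cb required in the cage.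

Step 16
Reactants: 23 Michael adduct; 24 methacrolein
Product: 25 anti-aldol adduct (Cc–Cd anti; isopropenyl carbinol)
Conditions: LiN(i-Pr)2, THF, −78 °C; then 24, −78 °C; AcOH, −78 °C
Reagents that add atoms: methacrolein 24 (CC(=C)C=O)
Why: Aldol addition of the kinetic E(O)-lithium enolate of the methyl ester (the only acidic C–H left, since Ca is quaternary) through a chair-like closed transition state gives the anti Cc–Cd relationship, and the aldehyde enters anti to the bulky quaternary Ca in the conformer whose Cb–H eclipses the enolate (allylic 1,3-strain), which fixes Cc relative to Cb.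

Step 17
Reactants: 25 anti-aldol adduct
Product: 27 α-hydroxy methyl ketone, via ozonide 26 (not isolated)
Conditions: O3, CH2Cl2, −78 °C; then Me2S, −78 °C → rt
Reagents that add atoms: ozone ([O-][O+]=O)
Why: Ozonolysis of the only remaining alkene and reductive cleavage of the ozonide unmask the methyl ketone without touching a stereocentre, the ethers, esters and the free carbinol being inert at −78 °C.

Step 18
Reactants: 27 α-hydroxy methyl ketone
Product: 29 cage triol benzyl ether (orthoester cage closed; silyl groups removed), via silylated cage 28 (not isolated)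
Conditions: (+)-camphor-10-sulfonic acid (cat.), 4 Å molecular sieves, CH2Cl2, rt; then HF·pyridine, pyridine, THF, 0 °C → rt
Reagents that add atoms: none
Why: Acid-catalysed intramolecular orthoester formation: the Cd hydroxyl adds to the γ-lactone carbonyl, the hemi-orthoester hydroxyl adds to the methyl ketone (5-exo) and the resulting hemiketal hydroxyl acylates on the methyl ester (5-exo) with loss of methanol to the sieves, which closes the tetrahydropyran, dioxolane and cage γ-lactone rings; the orthoester and ketal carbons can adopt only the configuration allowed by the fixed Ca, Cc and Cd centres, and buffered fluoride then cleaves the three silyl ethers.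

Step 19
Reactants: 29 cage triol benzyl ether
Product: 30 cage tetraol
Conditions: H2 (1 atm), Pd/C, EtOAc, rt
Reagents that add atoms: none
Why: Hydrogenolysis of the benzyl ether over palladium on carbon; no C=C bond is left, and the lactone, the orthoester and the alcohols are inert to H2.

Step 20
Reactants: 30 cage tetraol
Product: 32 Chermebilaene B, via lactol 31 (not isolated)
Conditions: TEMPO (cat.), PhI(OAc)2, CH2Cl2, rt
Reagents that add atoms: none
Why: Oxoammonium (TEMPO) oxidation picks the unhindered primary alcohol over the neopentyl primary, the secondary and the tertiary hydroxyls, the aldehyde is trapped by the neopentyl CH2OH as six-membered lactol 31, and this is oxidised on to δ-lactone ring B (oxidative lactonisation of a 1,5-diol) without forming or touching a stereocentre.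

**Compound list**

1 | (R)-(−)-carvone | CC1=CC[C@H](CC1=O)C(C)=C | starting material
2 | (5R)-5-(2-hydroxypropan-2-yl)-2-methylcyclohex-2-en-1-one | CC1=CC[C@@H](C(C)(C)O)CC1=O | intermediate
3 | (5R)-2-methyl-5-[2-(triethylsilyloxy)propan-2-yl]cyclohex-2-en-1-one | CC1=CC[C@@H](C(C)(C)O[Si](CC)(CC)CC)CC1=O | intermediate
4 | benzyl chloromethyl ether | ClCOCc1ccccc1 | starting material
5 | (5R,6R)-6-(benzyloxymethyl)-2-methyl-5-[2-(triethylsilyloxy)propan-2-yl]cyclohex-2-en-1-one, CH2OBn trans to the C5 group | CC1=CC[C@@H](C(C)(C)O[Si](CC)(CC)CC)[C@H](COCc2ccccc2)C1=O | intermediate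
6 | allyl bromide | C=CCBr | starting material
7 | (5R,6S)-6-allyl-6-(benzyloxymethyl)-2-methyl-5-[2-(triethylsilyloxy)propan-2-yl]cyclohex-2-en-1-one, CH2OBn cis and allyl trans to the C5 group | CC1=CC[C@@H](C(C)(C)O[Si](CC)(CC)CC)[C@](COCc2ccccc2)(CC=C)C1=O | intermediate
8 | 2,3-epoxy ketone of 7, epoxide oxygen trans to the C5 group | C[C@@]12O[C@@H]1C[C@@H](C(C)(C)O[Si](CC)(CC)CC)[C@](COCc3ccccc3)(CC=C)C2=O | intermediate
9 | transposed allylic alcohol, C3–OH trans to the C5 group, C1=C2 alkene | CC1=C[C@@](COCc2ccccc2)(CC=C)[C@H](C(C)(C)O[Si](CC)(CC)CC)C[C@H]1O | intermediate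
10 | transposed enone, C3 ketone and C1=C2 alkene | CC1=C[C@@](COCc2ccccc2)(CC=C)[C@H](C(C)(C)O[Si](CC)(CC)CC)CC1=O | intermediate
11 | cis allylic alcohol, C3–OH cis to the C5 group | CC1=C[C@@](COCc2ccccc2)(CC=C)[C@H](C(C)(C)O[Si](CC)(CC)CC)C[C@@H]1O | intermediate
12 | C3 tert-butyldimethylsilyl ether of 11 | CC1=C[C@@](COCc2ccccc2)(CC=C)[C@H](C(C)(C)O[Si](CC)(CC)CC)C[C@@H]1O[Si](C)(C)C(C)(C)C | intermediate
13 | bis(alkylborane) from 12, drawn as the bis-BH2 compound, boron on C1 trans to C3–O and on the chain terminus (not isolated) | C[C@H]1[C@@H](O[Si](C)(C)C(C)(C)C)C[C@@H](C(C)(C)O[Si](CC)(CC)CC)[C@](COCc2ccccc2)(CCCB)[C@@H]1B | intermediate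
14 | diol: C1–OH trans to the C2 methyl and C3–OTBS, which are cis to each other and to the C5 group; 3-hydroxypropyl arm on C6 | C[C@H]1[C@@H](O[Si](C)(C)C(C)(C)C)C[C@@H](C(C)(C)O[Si](CC)(CC)CC)[C@](COCc2ccccc2)(CCCO)[C@@H]1O | intermediate
15 | primary tert-butyldimethylsilyl ether of 14, C1–OH free | C[C@H]1[C@@H](O[Si](C)(C)C(C)(C)C)C[C@@H](C(C)(C)O[Si](CC)(CC)CC)[C@](COCc2ccccc2)(CCCO[Si](C)(C)C(C)(C)C)[C@@H]1O | intermediate
16 | ring-A ketone: C1 ketone, C2 methyl, C3–OTBS, C5 silyloxypropyl and C6 CH2OBn all cis, 3-silyloxypropyl arm trans | C[C@H]1[C@@H](O[Si](C)(C)C(C)(C)C)C[C@@H](C(C)(C)O[Si](CC)(CC)CC)[C@](COCc2ccccc2)(CCCO[Si](C)(C)C(C)(C)C)C1=O | intermediate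
17 | methyl acrylate | C=CC(=O)OC | starting material
18 | trivalent samarium alkoxide of the γ-hydroxy ester, drawn as the free alcohol (not isolated) | C[C@H]1[C@@H](O[Si](C)(C)C(C)(C)C)C[C@@H](C(C)(C)O[Si](CC)(CC)CC)[C@](COCc2ccccc2)(CCCO[Si](C)(C)C(C)(C)C)[C@]1(O)CCC(=O)OC | intermediate
19 | spiro γ-lactone, ring C as lactone, lactone oxygen on C1 cis to the C2, C3 and C5 substituents | C[C@H]1[C@@H](O[Si](C)(C)C(C)(C)C)C[C@@H](C(C)(C)O[Si](CC)(CC)CC)[C@](COCc2ccccc2)(CCCO[Si](C)(C)C(C)(C)C)[C@]12CCC(=O)O2 | intermediate
20 | iodomethane | CI | starting material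
21 | α-methyl spiro γ-lactone, either epimer at Ca | C[C@H]1[C@@H](O[Si](C)(C)C(C)(C)C)C[C@@H](C(C)(C)O[Si](CC)(CC)CC)[C@](COCc2ccccc2)(CCCO[Si](C)(C)C(C)(C)C)[C@]12CC(C)C(=O)O2 | intermediate
22 | methyl (E)-crotonate | C/C=C/C(=O)OC | starting material
23 | Michael adduct: quaternary Ca (methyl, lactone) bonded to Cb (CH–CH3) carrying CH2CO2Me | C[C@H]1[C@@H](O[Si](C)(C)C(C)(C)C)C[C@@H](C(C)(C)O[Si](CC)(CC)CC)[C@](COCc2ccccc2)(CCCO[Si](C)(C)C(C)(C)C)[C@]12C[C@](C)([C@@H](C)CC(=O)OC)C(=O)O2 | intermediate
24 | methacrolein | CC(=C)C=O | starting material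
25 | anti-aldol adduct: Cc bears CO2Me, Cd bears OH and isopropenyl | C[C@H]1[C@@H](O[Si](C)(C)C(C)(C)C)C[C@@H](C(C)(C)O[Si](CC)(CC)CC)[C@](COCc2ccccc2)(CCCO[Si](C)(C)C(C)(C)C)[C@]12C[C@](C)([C@@H](C)[C@H]([C@H](O)C(C)=C)C(=O)OC)C(=O)O2 | intermediate
26 | ozonide (3-methyl-1,2,4-trioxolan-3-yl carbinol) of 25 (not isolated) | C[C@H]1[C@@H](O[Si](C)(C)C(C)(C)C)C[C@@H](C(C)(C)O[Si](CC)(CC)CC)[C@](COCc2ccccc2)(CCCO[Si](C)(C)C(C)(C)C)[C@]12C[C@](C)([C@@H](C)[C@H]([C@H](O)C3(C)OCOO3)C(=O)OC)C(=O)O2 | intermediate
27 | α-hydroxy methyl ketone | C[C@H]1[C@@H](O[Si](C)(C)C(C)(C)C)C[C@@H](C(C)(C)O[Si](CC)(CC)CC)[C@](COCc2ccccc2)(CCCO[Si](C)(C)C(C)(C)C)[C@]12C[C@](C)([C@@H](C)[C@H]([C@H](O)C(C)=O)C(=O)OC)C(=O)O2 | intermediate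
28 | silylated orthoester cage (not isolated) | C[C@H]1[C@@H](O[Si](C)(C)C(C)(C)C)C[C@@H](C(C)(C)O[Si](CC)(CC)CC)[C@](COCc2ccccc2)(CCCO[Si](C)(C)C(C)(C)C)[C@]12C[C@]1(C)[C@@H](C)[C@H]3C(=O)O[C@@]4(C)O[C@@]1(O[C@@H]34)O2 | intermediate
29 | cage triol benzyl ether: C3–OH, tertiary OH and 3-hydroxypropyl free, CH2OBn on C6 | C[C@H]1[C@@H](O)C[C@@H](C(C)(C)O)[C@](COCc2ccccc2)(CCCO)[C@]12C[C@]1(C)[C@@H](C)[C@H]3C(=O)O[C@@]4(C)O[C@@]1(O[C@@H]34)O2 | intermediate
30 | cage tetraol: hydroxymethyl and 3-hydroxypropyl on C6 | C[C@H]1[C@@H](O)C[C@@H](C(C)(C)O)[C@](CO)(CCCO)[C@]12C[C@]1(C)[C@@H](C)[C@H]3C(=O)O[C@@]4(C)O[C@@]1(O[C@@H]34)O2 | intermediate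
31 | ring-B lactol, both anomers (not isolated) | C[C@H]1[C@@H](O)C[C@@H](C(C)(C)O)[C@]2(CCC(O)OC2)[C@]12C[C@]1(C)[C@@H](C)[C@H]3C(=O)O[C@@]4(C)O[C@@]1(O[C@@H]34)O2 | intermediate
32 | Chermebilaene B | C[C@H]1[C@@H](O)C[C@@H](C(C)(C)O)[C@]2(CCC(=O)OC2)[C@]12C[C@]1(C)[C@@H](C)[C@H]3C(=O)O[C@@]4(C)O[C@@]1(O[C@@H]34)O2 | target

**Step count and risks**

Total: 20 steps. Longest linear sequence: 20 steps from (R)-carvone; all other starting materials are commercial.

Steps most likely to fail:

1. Step 15. The hindered enolate may add slowly and lose protons to the enoate instead, and the discrimination between the two faces of the crotonate may be poor if an open transition state competes with the closed one. The fallback sets out from 21. Deprotonation with LiN(i-Pr)2 and trapping with Me3SiCl gives the trimethylsilyl ketene acetal F1. A Mukaiyama–Michael addition of F1 to (E)-3-crotonoyl-1,3-oxazolidin-2-one, catalysed by Cu(OTf)2 with a tert-butyl-bis(oxazoline) ligand, gives the imide F2. The chelating divalent copper complex, not the enolate, then selects the face of the acceptor, and the ligand antipode is chosen for the required Cb configuration. MeOMgBr in MeOH/CH2Cl2 at 0 °C exchanges the oxazolidinone for methoxide, and the route is rejoined at 23.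

2. Step 16. The anti selectivity of the lithium aldol may erode through a competing boat transition state, and the aldolate may revert on warming. The fallback sets out from 23. The E(O)-enolate is silylated (LiN(i-Pr)2, Me3SiCl, −78 °C) to the methyl trimethylsilyl ketene acetal F3. A BF3·OEt2-mediated Mukaiyama aldol addition of F3 to methacrolein in CH2Cl2 at −78 °C runs through an open transition state, which is usually anti-selective and is subject to the same allylic-strain control of the enolate face. It gives 25 after aqueous work-up.

3. Step 6. Hydrazone formation at the C1 carbonyl, flanked by quaternary C6 and the epoxide carbon, may be too slow, so that hydrazine opens the epoxide or adventitious diimide reduces the allyl group. The fallback sets out from 7. Luche reduction (NaBH4, CeCl3·7H2O, MeOH) delivers hydride anti to the axial benzyloxymethyl group and gives the C1 allylic alcohol F4. A suprafacial 1,3-transposition of its perrhenate ester with catalytic Ph3SiOReO3 in Et2O then moves the hydroxyl to the less hindered C3 on the same ring face. This arrives at 11 and bypasses 8, 9 and 10.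

**Further compounds**

F1 | step 15 | trimethylsilyl ketene acetal of lactone 21 | C[C@H]1[C@@H](O[Si](C)(C)C(C)(C)C)C[C@@H](C(C)(C)O[Si](CC)(CC)CC)[C@](COCc2ccccc2)(CCCO[Si](C)(C)C(C)(C)C)[C@]12CC(C)=C(O[Si](C)(C)C)O2
F2 | step 15 | N-acyl oxazolidinone Michael adduct (imide analogue of 23) | C[C@H]1[C@@H](O[Si](C)(C)C(C)(C)C)C[C@@H](C(C)(C)O[Si](CC)(CC)CC)[C@](COCc2ccccc2)(CCCO[Si](C)(C)C(C)(C)C)[C@]12C[C@](C)([C@@H](C)CC(=O)N3CCOC3=O)C(=O)O2
F3 | step 16 | methyl trimethylsilyl ketene acetal of ester 23 (Cb trans to OSiMe3) | C[C@H]1[C@@H](O[Si](C)(C)C(C)(C)C)C[C@@H](C(C)(C)O[Si](CC)(CC)CC)[C@](COCc2ccccc2)(CCCO[Si](C)(C)C(C)(C)C)[C@]12C[C@](C)([C@@H](C)/C=C(/O[Si](C)(C)C)OC)C(=O)O2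
F4 | step 6 | C1 allylic alcohol from 7 (C1–OH cis to CH2OBn and the C5 group) | CC1=CC[C@@H](C(C)(C)O[Si](CC)(CC)CC)[C@](COCc2ccccc2)(CC=C)[C@H]1O
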